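Ring A of the target carries a cis diol at C2/C3 next to a quaternary C4 bearing a formyl group (C19), so C2 and C3 are both former carbonyl carbons. Everything rests on disconnecting the C2–C3 bond: a reductive aldehyde–aldehyde coupling with SmI2 closes ring A, creates C2, C3 and C4 at once and leaves the unused formyl group as C19. Its precursor is a ring-B cyclohexene (C7=C8, side chain at C9 in place) whose C10 carries a CH2CHO arm and whose C5 carries a C(CH3)(CHO)2 unit, made from (S)-carvone, allyl bromide and an (R)-3-methylglutarate half ester and released by triple oxidation of a triol.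

Key step: step 22

Remark: atoms are numbered as in the labdane skeleton of the target (2S,3R,4S,5S,9R,10S,13R; enantio-labdane series); centres drawn without a descriptor (C6 in 2, C4 in 5–7, C9 in 16, the carbinol in 22) are epimer mixtures that are erased later, and metal enolates or alkoxides that live only until work-up are not numbered.

**Ring-B fragment (steps 1–6)**

Step 1
Reactants: 1 (S)-carvone
Product: 2 6-methylcarvone
Conditions: LiN(i-Pr)2, THF, −78 °C; MeI, −78 → 0 °C
Reagents that add atoms: iodomethane, CI
Why: Kinetic deprotonation at C6, the only α′ position, gives the cross-conjugated lithium dienolate, and its SN2 methylation (enolate alkylation) installs the future C20 methyl; the new C6 centre is of no consequence because it becomes trigonal again in step 2.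

Step 2
Reactants: 2 6-methylcarvone; 3 allyl bromide
Product: 4 allyl methyl enone
Conditions: LiN(i-Pr)2, THF, −78 °C; allyl bromide, DMPU, −78 °C → rt
Reagents that add atoms: none
Why: A second enolate alkylation builds the quaternary centre that becomes C10, the allyl group entering on the face opposite the neighbouring isopropenyl group (which stands pseudoaxial to avoid allylic strain with the enolate methyl), so that methyl and isopropenyl end cis and the future C1–C2 arm trans to the future C4 unit.

Step 3
Reactants: 4 allyl methyl enone
Product: 5 epoxide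
Conditions: mCPBA (1.0 equiv), NaHCO3, CH2Cl2, 0 °C
Reagents that add atoms: 3-chloroperoxybenzoic acid, OOC(=O)c1cccc(Cl)c1
Why: Prilezhaev epoxidation is electrophilic, so the 1,1-disubstituted isopropenyl alkene should react ahead of the monosubstituted allyl alkene and the electron-poor enone; the epoxide carbon is formed as both epimers, which converge at diol 8.

Step 4
Reactants: 5 epoxide
Product: 6 α-methyl aldehyde
Conditions: BF3·OEt2 (0.3 equiv), CH2Cl2, −78 °C
Reagents that add atoms: none
Why: Meinwald rearrangement: the Lewis acid opens the 2,2-disubstituted epoxide at its tertiary carbon and a 1,2-hydride shift gives the α-methyl aldehyde (the future C4 with one of its carbonyl carbons), again as an inconsequential epimer mixture.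

Step 5
Reactants: 6 α-methyl aldehyde
Product: 8 keto diol, via hydroxymethyl aldehyde 7 (not isolated)
Conditions: 37% aq. HCHO, K2CO3, MeOH, rt; then NaBH4, −40 °C
Reagents that add atoms: formaldehyde, C=O
Why: Crossed aldol addition to formaldehyde takes place at the aldehyde α-carbon, the only readily enolisable position since the ketone has no α′ hydrogen, and makes C4 quaternary; borohydride then reduces the neopentyl aldehyde far faster than the hindered conjugated ketone at low temperature, giving a 1,3-diol in which C4 carries two identical arms and is no stereocentre.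

Step 6
Reactants: 8 keto diol
Product: 9 acetonide ketone
Conditions: Me2C(OMe)2, PPTS (cat.), acetone, rt
Reagents that add atoms: 2,2-dimethoxypropane, COC(C)(C)OC
Why: Acid-catalysed transketalisation closes the 1,3-dioxane acetonide, which masks the diol against the organolithium, chromium, hydride and Mitsunobu reagents that follow.

**Side-chain fragment (steps 7–10)**

Step 7
Reactants: 10 methyl hydrogen (R)-3-methylglutarate
Product: 11 methyl (R)-5-hydroxy-3-methylpentanoate
Conditions: BH3·SMe2, THF, 0 °C → rt
Reagents that add atoms: none
Why: Borane reduces a carboxylic acid much faster than an ester (chemoselective borane reduction), so the acid terminus becomes the future C11 carbinol and the ester terminus stays as the future C15 carboxyl, the stereocentre (future C13) being untouched.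

Step 8
Reactants: 11 methyl (R)-5-hydroxy-3-methylpentanoate
Product: 12 methyl (S)-5-iodo-3-methylpentanoate
Conditions: I2, PPh3, imidazole, CH2Cl2, 0 °C → rt
Reagents that add atoms: iodine, II
Why: Appel-type iodination: the alkoxyphosphonium ion is displaced by iodide in an SN2 reaction at the primary carbon, and the stereocentre is not involved (its descriptor changes only through ligand priorities).

Step 9
Reactants: 12 methyl (S)-5-iodo-3-methylpentanoate
Product: 13 (S)-5-iodo-3-methylpentan-1-ol
Conditions: i-Bu2AlH (2.2 equiv), CH2Cl2, −78 → 0 °C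
Reagents that add atoms: none
Why: Hydride reduction of the ester by the electrophilic aluminium hydride gives the primary alcohol, while the primary alkyl iodide is inert to this reagent at low temperature.

Step 10
Reactants: 13 (S)-5-iodo-3-methylpentan-1-ol
Product: 14 iodo silyl ether
Conditions: t-BuMe2SiCl, imidazole, CH2Cl2, rt
Reagents that add atoms: tert-butyl(chloro)dimethylsilane, CC(C)(C)[Si](C)(C)Cl
Why: Imidazole-promoted silylation of the primary alcohol gives a silyl ether that withstands iodine–lithium exchange and carbonyl addition.

**Union, ring-B adjustment and release of the precursor (steps 11–21)**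

Step 11
Reactants: 9 acetonide ketone; 14 iodo silyl ether
Product: 16 tertiary allylic alcohol, via alkyllithium 15 (not isolated)
Conditions: 14, t-BuLi (2.1 equiv), Et2O/pentane, −78 °C; then 9, THF, −78 → −20 °C
Reagents that add atoms: none
Why: Iodine–lithium exchange gives the primary alkyllithium, which adds 1,2 to the enone carbonyl (which has no α′ hydrogen) and forms the C9–C11 bond; the carbinol configuration is irrelevant because C9 becomes trigonal in step 12.

Step 12
Reactants: 16 tertiary allylic alcohol
Product: 17 enone silyl ether
Conditions: [C5H5NH][CrO3Cl] (3 equiv), 4 Å molecular sieves, CH2Cl2, rt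
Reagents that add atoms: pyridinium chlorochromate, [C5H5NH][CrO3Cl] (supplies the carbonyl oxygen), [O-][Cr](=O)(=O)Cl.c1cc[nH+]cc1
Why: Babler–Dauben oxidative transposition: the tertiary allylic chromate ester undergoes a [3,3] shift to C7 and is oxidised there, which gives the C7 ketone conjugated with a C8=C9 double bond.

Step 13
Reactants: 17 enone silyl ether
Product: 18 enone alcohol
Conditions: Bu4NF, THF, 0 °C → rt
Reagents that add atoms: none
Why: Fluoride cleaves the silicon–oxygen bond (desilylation) and frees the C15 hydroxyl without touching the acetonide, the enone or the allyl group.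

Step 14
Reactants: 18 enone alcohol
Product: 20 enone acid, via aldehyde 19 (not isolated)
Conditions: TEMPO (cat.), NaClO2, NaOCl (cat.), MeCN/phosphate buffer (pH 6.7), 35 °C
Reagents that add atoms: sodium chlorite (NaClO2), [Na+].[O-]Cl=O
Why: The oxoammonium ion from TEMPO oxidises the primary alcohol to the aldehyde and chlorite takes the aldehyde on to the acid (TEMPO/chlorite oxidation) at almost neutral pH, where acetonide, terminal alkene and enone persist.

Step 15
Reactants: 20 enone acid
Product: 21 enone tert-butyl ester
Conditions: t-BuOC(=NH)CCl3, CH2Cl2/cyclohexane, rt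
Reagents that add atoms: tert-butyl 2,2,2-trichloroacetimidate, CC(C)(C)OC(=N)C(Cl)(Cl)Cl
Why: The carboxylic acid protonates the trichloroacetimidate and is O-alkylated by the tert-butyl cation equivalent so formed (imidate esterification), with no added acid that could open the acetonide.

Step 16
Reactants: 21 enone tert-butyl ester
Product: 23 keto aldehyde, via vicinal diol 22 (not isolated)
Conditions: K2OsO4·2H2O (cat.), NaIO4, 2,6-lutidine, dioxane/H2O, rt
Reagents that add atoms: sodium periodate (NaIO4), [Na+].[O-]I(=O)(=O)=O; water, O (oxygen reaches the substrate through the osmium catalyst)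
Why: Lemieux–Johnson cleavage: osmium tetroxide generated in situ dihydroxylates the terminal alkene only, the tetrasubstituted enone double bond being electron-poor and hindered, and periodate cleaves the diol to the C2 aldehyde with loss of formaldehyde.

Step 17
Reactants: 23 keto aldehyde
Product: 24 diol
Conditions: NaBH4, CeCl3·7H2O, MeOH, −40 → 0 °C
Reagents that add atoms: none
Why: Luche reduction converts the aldehyde into the C2 carbinol and reduces the enone 1,2; hydride enters C7 axially on the face of the axial C5 hydrogen, anti to the axial C10 methyl, so the new C7 hydroxyl is equatorial and cis to the C5 substituent, as in the reduction of carvone to cis-carveol.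

Step 18
Reactants: 24 diol
Product: 25 triethylsilyl ether
Conditions: Et3SiCl (1.05 equiv), imidazole, CH2Cl2, −78 → −40 °C
Reagents that add atoms: chlorotriethylsilane, CC[Si](CC)(CC)Cl
Why: Silylation is much faster at the unhindered primary C2 hydroxyl than at the secondary C7 hydroxyl next to the C8 methyl group (site-selective silylation), which leaves the allylic alcohol free for step 19.

Step 19
Reactants: 25 triethylsilyl ether
Product: 28 Δ7 alkene, via sulfonylhydrazine 26 (not isolated), via allylic diazene 27 (not isolated)
Conditions: PPh3, DEAD, 2-O2NC6H4SO2NHNH2, THF, −30 °C → rt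
Reagents that add atoms: none
Why: Mitsunobu displacement of the C7 hydroxyl by the sulfonylhydrazide with inversion, loss of the sulfinic acid and retro-ene expulsion of dinitrogen from the allylic diazene (reductive 1,3-transposition of an allylic alcohol) shift the double bond to C7=C8 and deliver hydrogen to C9 on the face of the inverted C7–N bond, that is anti to the C10 methyl, so that the side chain ends equatorial and cis to that methyl as in the target.

Step 20
Reactants: 28 Δ7 alkene
Product: 29 triol
Conditions: PPTS, MeOH, 40 °C
Reagents that add atoms: none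
Why: Mild acid-catalysed methanolysis removes the acetonide and the triethylsilyl ether in one operation (transketalisation and desilylation), under which the tert-butyl ester and the trisubstituted alkene are stable.

Step 21
Reactants: 29 triol
Product: 30 seco-ring-A trialdehyde
Conditions: (COCl)2, DMSO, CH2Cl2, −78 °C; Et3N, −78 → −20 °C; used crude at once
Reagents that add atoms: none
Why: Swern oxidation converts all three primary hydroxyls into alkoxysulfonium ions before the base is added, so the three aldehydes are released together, without hydroxy aldehyde (lactol) stages and without over-oxidation, and the geminal dialdehyde cannot enolise.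

**Ring closure and end game (steps 22–24)**

Step 22
Reactants: 30 seco-ring-A trialdehyde
Product: 31 ring-A diol aldehyde
Conditions: SmI2 (2.1 equiv, 0.1 M in THF) added slowly to 30 and t-BuOH (2 equiv) in THF (0.01 M), −78 °C; aq. NH4Cl
Reagents that add atoms: none
Why: One electron from divalent samarium goes to the unhindered C2 aldehyde; the samarium ketyl adds to one formyl group on C4 while trivalent samarium bridges both oxygens, and a second electron followed by protonation gives the diol. The closest known reaction is the SmI2 pinacol cyclisation of 1,6-dialdehydes to cis-cyclohexane-1,2-diols. Ring A closes by 6-exo-trig attack of the C2 ketyl carbon on the C3 carbonyl through a chair fused trans to ring B. The cis relation of the C2 and C3 oxygens comes from the samarium bridge; the face comes from the chair that keeps the C2 oxygen equatorial, away from the axial C10 methyl, which puts the C3 oxygen axial on the face opposite that methyl; C4 is fixed because the formyl group that does not react takes the axial site syn to the C10 methyl and leaves the larger methyl equatorial. The step needs selection between two diastereotopic formyl groups and restraint from 3-exo coupling of the geminal pair and from reduction of the surviving aldehyde; the first is secured by the trans-diequatorial arms on C10 and C5, which pre-organise one chair, the others by the faster six-membered closure, low temperature and a bare two equivalents of reductant added last.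

Step 23
Reactants: 31 ring-A diol aldehyde
Product: 32 2-acetate
Conditions: Ac2O (1.1 equiv), pyridine, CH2Cl2, 0 °C
Reagents that add atoms: acetic anhydride, CC(=O)OC(C)=O
Why: Acylation is faster at the equatorial C2 hydroxyl than at the axial C3 hydroxyl, which is flanked by the quaternary C4 (site-selective esterification of a cis diol).

Step 24
Reactants: 32 2-acetate
Product: 33 target acid
Conditions: CF3CO2H/CH2Cl2 (1:4), 0 °C
Reagents that add atoms: none
Why: Acidolysis of the tert-butyl ester through the tert-butyl cation (loss of 2-methylpropene) frees the C15 acid under conditions that leave the secondary acetate, the aldehyde and the alkene unchanged.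

**Compound list**

1 | (S)-carvone, (5S)-2-methyl-5-(prop-1-en-2-yl)cyclohex-2-en-1-one | CC1=CC[C@@H](CC1=O)C(C)=C | starting material
2 | 6-methylcarvone, (5S)-2,6-dimethyl-5-(prop-1-en-2-yl)cyclohex-2-en-1-one, both C6 epimers | CC1C(=O)C(C)=CC[C@@H]1C(C)=C | intermediate
3 | allyl bromide, 3-bromoprop-1-ene | C=CCBr | starting material
4 | allyl methyl enone, (5R,6R)-2,6-dimethyl-6-(prop-2-en-1-yl)-5-(prop-1-en-2-yl)cyclohex-2-en-1-one (allyl trans to isopropenyl) | C=CC[C@@]1(C)C(=O)C(C)=CC[C@@H]1C(C)=C | intermediate
5 | epoxide: 4 with the isopropenyl group as 2-methyloxiran-2-yl, both epoxide epimers | C=CC[C@@]1(C)C(=O)C(C)=CC[C@@H]1C2(C)CO2 | intermediate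
6 | α-methyl aldehyde: 4 with the isopropenyl group as CH(CH3)CHO, both C4 epimers | C=CC[C@@]1(C)C(=O)C(C)=CC[C@@H]1C(C)C=O | intermediate
7 | hydroxymethyl aldehyde: 4 with the isopropenyl group as C(CH3)(CH2OH)CHO, both C4 epimers | C=CC[C@@]1(C)C(=O)C(C)=CC[C@@H]1C(C)(CO)C=O | intermediate (not isolated)
8 | keto diol, (5R,6R)-5-(1,3-dihydroxy-2-methylpropan-2-yl)-2,6-dimethyl-6-(prop-2-en-1-yl)cyclohex-2-en-1-one | C=CC[C@@]1(C)C(=O)C(C)=CC[C@@H]1C(C)(CO)CO | intermediate
9 | acetonide ketone, (5R,6R)-2,6-dimethyl-6-(prop-2-en-1-yl)-5-(2,2,5-trimethyl-1,3-dioxan-5-yl)cyclohex-2-en-1-one | C=CC[C@@]1(C)C(=O)C(C)=CC[C@@H]1C2(C)COC(C)(C)OC2 | intermediate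
10 | methyl hydrogen (R)-3-methylglutarate | OC(=O)C[C@@H](C)CC(=O)OC | starting material
11 | methyl (R)-5-hydroxy-3-methylpentanoate | OCC[C@@H](C)CC(=O)OC | intermediate
12 | methyl (S)-5-iodo-3-methylpentanoate | ICC[C@@H](C)CC(=O)OC | intermediate
13 | (S)-5-iodo-3-methylpentan-1-ol | ICC[C@@H](C)CCO | intermediate
14 | iodo silyl ether, (S)-tert-butyl[(5-iodo-3-methylpentyl)oxy]dimethylsilane | ICC[C@@H](C)CCO[Si](C)(C)C(C)(C)C | intermediate
15 | alkyllithium: 14 with lithium in place of iodine | [Li]CC[C@@H](C)CCO[Si](C)(C)C(C)(C)C | intermediate (not isolated)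
16 | tertiary allylic alcohol: 1,2-adduct of 15 to the carbonyl of 9, both C9 epimers | C=CC[C@@]1(C)C(O)(CC[C@@H](C)CCO[Si](C)(C)C(C)(C)C)C(C)=CC[C@@H]1C2(C)COC(C)(C)OC2 | intermediate
17 | enone silyl ether: 4-allyl-3-[5-(tert-butyldimethylsilyloxy)-3-methylpentyl]-2,4-dimethyl-5-(2,2,5-trimethyl-1,3-dioxan-5-yl)cyclohex-2-en-1-one (C7 ketone, C8=C9; C10 methyl cis to the C5 substituent) | C=CC[C@@]1(C)C(CC[C@@H](C)CCO[Si](C)(C)C(C)(C)C)=C(C)C(=O)C[C@@H]1C2(C)COC(C)(C)OC2 | intermediate
18 | enone alcohol: 17 with free C15 hydroxyl | C=CC[C@@]1(C)C(CC[C@@H](C)CCO)=C(C)C(=O)C[C@@H]1C2(C)COC(C)(C)OC2 | intermediate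
19 | enone aldehyde: 18 with C15 as CHO | C=CC[C@@]1(C)C(CC[C@@H](C)CC=O)=C(C)C(=O)C[C@@H]1C2(C)COC(C)(C)OC2 | intermediate (not isolated)
20 | enone acid: 18 with C15 as CO2H | C=CC[C@@]1(C)C(CC[C@@H](C)CC(=O)O)=C(C)C(=O)C[C@@H]1C2(C)COC(C)(C)OC2 | intermediate
21 | enone tert-butyl ester | C=CC[C@@]1(C)C(CC[C@@H](C)CC(=O)OC(C)(C)C)=C(C)C(=O)C[C@@H]1C2(C)COC(C)(C)OC2 | intermediate
22 | vicinal diol: 21 with 2,3-dihydroxypropyl in place of allyl, both carbinol epimers | OCC(O)C[C@@]1(C)C(CC[C@@H](C)CC(=O)OC(C)(C)C)=C(C)C(=O)C[C@@H]1C2(C)COC(C)(C)OC2 | intermediate (not isolated)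
23 | keto aldehyde: 21 with the C10 arm as CH2CHO | O=CC[C@@]1(C)C(CC[C@@H](C)CC(=O)OC(C)(C)C)=C(C)C(=O)C[C@@H]1C2(C)COC(C)(C)OC2 | intermediate
24 | diol: C2 primary alcohol and C7 allylic alcohol, the C7 hydroxyl cis to the C5 substituent | OCC[C@@]1(C)C(CC[C@@H](C)CC(=O)OC(C)(C)C)=C(C)[C@H](O)C[C@@H]1C2(C)COC(C)(C)OC2 | intermediate
25 | triethylsilyl ether: 24 silylated at the C2 oxygen, C7 hydroxyl free | CC[Si](CC)(CC)OCC[C@@]1(C)C(CC[C@@H](C)CC(=O)OC(C)(C)C)=C(C)[C@H](O)C[C@@H]1C2(C)COC(C)(C)OC2 | intermediate
26 | sulfonylhydrazine: C7–N(NH2)SO2C6H4-2-NO2, C7 inverted | CC[Si](CC)(CC)OCC[C@@]1(C)C(CC[C@@H](C)CC(=O)OC(C)(C)C)=C(C)[C@@H](N(N)S(=O)(=O)c3ccccc3[N+](=O)[O-])C[C@@H]1C2(C)COC(C)(C)OC2 | intermediate (not isolated)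
27 | allylic diazene: C7–N=NH | CC[Si](CC)(CC)OCC[C@@]1(C)C(CC[C@@H](C)CC(=O)OC(C)(C)C)=C(C)[C@@H](N=N)C[C@@H]1C2(C)COC(C)(C)OC2 | intermediate (not isolated)
28 | Δ7 alkene: C7=C8, H9 anti to the C10 methyl; C2–OSiEt3, acetonide, tert-butyl ester | CC[Si](CC)(CC)OCC[C@@]1(C)[C@H](CC[C@@H](C)CC(=O)OC(C)(C)C)C(C)=CC[C@@H]1C2(C)COC(C)(C)OC2 | intermediate
29 | triol: C10 arm CH2CH2OH, C5 arm C(CH3)(CH2OH)2, tert-butyl ester | OCC[C@@]1(C)[C@H](CC[C@@H](C)CC(=O)OC(C)(C)C)C(C)=CC[C@@H]1C(C)(CO)CO | intermediate
30 | seco-ring-A trialdehyde, tert-butyl (5S,9R,10S,13R)-2,3,19-trioxo-2,3-secolabd-7-en-15-oate | O=CC[C@@]1(C)[C@H](CC[C@@H](C)CC(=O)OC(C)(C)C)C(C)=CC[C@@H]1C(C)(C=O)C=O | intermediate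
31 | ring-A diol aldehyde, tert-butyl (2S,3R,4S,5S,9R,10S,13R)-2,3-dihydroxy-19-oxolabd-7-en-15-oate | O[C@H]1C[C@@]2(C)[C@H](CC[C@@H](C)CC(=O)OC(C)(C)C)C(C)=CC[C@@H]2[C@](C)(C=O)[C@H]1O | intermediate
32 | 2-acetate, tert-butyl (2S,3R,4S,5S,9R,10S,13R)-2-acetoxy-3-hydroxy-19-oxolabd-7-en-15-oate | CC(=O)O[C@H]1C[C@@]2(C)[C@H](CC[C@@H](C)CC(=O)OC(C)(C)C)C(C)=CC[C@@H]2[C@](C)(C=O)[C@H]1O | intermediate
33 | CNP0180877.1, (2S,3R,4S,5S,9R,10S,13R)-2-acetoxy-3-hydroxy-19-oxolabd-7-en-15-oic acid | CC(=O)O[C@H]1C[C@@]2(C)[C@H](CC[C@@H](C)CC(=O)O)C(C)=CC[C@@H]2[C@](C)(C=O)[C@H]1O | target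

**Step count**

Total: 24 steps. Longest linear sequence: 20 steps from (S)-carvone (steps 1–6 and 11–24); the side chain takes 4 steps (7–10).

**Steps most likely to fail**

(a) Step 22. The reduction may not stop at the diol: the surviving formyl group sits next to a samarium alkoxide and may be reduced in turn, while holding the reductant back leaves uncyclised material. The fallback sets out from 30 and no longer asks the reagent to stop. With an excess of SmI2 in THF/MeOH at −78 → 0 °C, ring closure and reduction of the third formyl group should both run to completion and give the ring-closed triol tert-butyl ester F1. Its primary neopentyl alcohol would then be oxidised selectively with TEMPO (cat.), N-chlorosuccinimide and Bu4NCl in CH2Cl2/aqueous NaHCO3–K2CO3, a system that leaves secondary alcohols alone. This returns the route to 31.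

(b) Step 19. The Mitsunobu displacement at the hindered secondary allylic carbinol may give way to elimination or to attack at the far allyl terminus, so that no diazene forms at C7. The fallback sets out from 25. Formylation with formic acetic anhydride and pyridine at 0 °C should give the allylic formate F2. With Pd(OAc)2 (cat.) and PBu3 in dioxane at reflux, zerovalent palladium formed in situ ionises the formate with inversion, carbon dioxide is lost, and the palladium hydride delivers hydrogen to the more substituted allyl terminus C9. The hydrogen arrives on the face opposite the departed formate, which is the face served in the main step, with the double bond at C7=C8. The route is rejoined at 28.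

(c) Step 24. Under acid the acetyl group may migrate from O2 to the cis O3 through a cyclic orthoacid, and the C7=C8 bond may be protonated during the longer exposure that the ester cleavage needs. The fallback sets out from 31 and reverses the last two operations. The tert-butyl ester is cleaved first (CF3CO2H/CH2Cl2, 0 °C) to the dihydroxy aldehyde acid F3, which carries no acyl group that could migrate. F3 is then acetylated at the equatorial C2 hydroxyl (Ac2O, pyridine, 0 °C; the carboxylic acid is recovered on aqueous work-up), which comes back to the route at 33.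

**Further compounds**

F1 | step 22 | ring-closed triol tert-butyl ester, tert-butyl 2,3,19-trihydroxylabd-7-en-15-oate with the configuration of 31 | O[C@H]1C[C@@]2(C)[C@H](CC[C@@H](C)CC(=O)OC(C)(C)C)C(C)=CC[C@@H]2[C@](C)(CO)[C@H]1O
F2 | step 19 | allylic formate: 25 with the C7 hydroxyl as OCHO, C7 configuration unchanged | CC[Si](CC)(CC)OCC[C@@]1(C)C(CC[C@@H](C)CC(=O)OC(C)(C)C)=C(C)[C@H](OC=O)C[C@@H]1C2(C)COC(C)(C)OC2
F3 | step 24 | dihydroxy aldehyde acid, (2S,3R,4S,5S,9R,10S,13R)-2,3-dihydroxy-19-oxolabd-7-en-15-oic acid | O[C@H]1C[C@@]2(C)[C@H](CC[C@@H](C)CC(=O)O)C(C)=CC[C@@H]2[C@](C)(C=O)[C@H]1O
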